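(The readings were computed from invented constants, noise included.)

A small charge of dissolved gas has to serve a large charge of complex: the solution holds at most 9.4 mM of gas, and at one gas per exchange south-east calls for 18.3 such fillings.

common to all: gas 9.4 mM (held)

| run | starting complex | remark | time |
|---|---|---|---|
| spring | 0.028 M | run made earlier |  |
| dawn | 0.11 M | run made earlier |  |
| north | 0.020 M |  | 1.2 min |
| south-east | 0.086 M |  | 4.0 min |

| run | time / min | complex with two exchanged / % |
|---|---|---|
| spring | 0.250 | 2 |
| spring | 0.417 | 14 |
| spring | 0.833 | 35 |
| spring | 1.33 | 68 |
| spring | 3.00 | 98 |
| dawn | 0.250 | 0 |
| dawn | 0.667 | 8 |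
| dawn | 1.33 | 19 |
| dawn | 2.00 | 44 |
| dawn | 3.00 | 77 |

(readings scatter by 2 percentage points)

* the winner by amount of complex with two exchanged, in percent of the starting complex charged; "neither" if no more than 2 percentage points parts them (north / south-east / neither)
* how much complex with two exchanged is there at the end, in percent of the starting complex charged: north
* how much complex with two exchanged is there at the end, in percent of the starting complex charged: south-east

- at the start none of the gas is in solution

The reckoning here is separate from the forecast and builds the flask in stages. First comes the exchange alone, in a solution taken as full. The complex then decays pseudo-first-order, and the tail of the spring run reads, with the scatter on its last reading: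

κ = 1.66 min⁻¹

Next comes the crossing of gas. In the balance of dissolved gas, a flask that uses gas as fast as it crosses climbs on a straight line, and half conversion of a charge costs as much gas as the charge of starting complex. Interpolated between the two readings on either side of half conversion, the half-time of the spring run is 1.06 min, and that of the dawn run is:

dawn half-time = 2.18 min

S = (difference of charges)/(difference of half-times) = 0.0730 M min⁻¹

S is the uptake rate, the gas taken up per minute by a flask on the straight line. The rest of the start-up is lumped into an offset, a = 0.675 min, so that:

T = a + [starting complex]/S

Past T, the conversion follows the lower of two curves: the line, 0.5 + S(t − T)/(2[starting complex]), and the tail, 1 − 0.5exp(−κ(t − T)).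

North: T = 0.949 min, line 95.8 %, tail 67.0 %.

South-east: T = 1.85 min, line 141 %, tail 98.6 %.

The forecast names south-east as winner, with 70 % for north and 93 % for south-east, reasoning that “time scales roughly as the square root of concentration”. Its south-east figure lies lower than the one reckoned here.

The flasks give south-east as winner, with 65.8 % for north and 98.2 % for south-east, which is 5.2 percentage points above the forecast.

    gas ⇌ incoming ligand, rate k1*(csat - [incoming ligand]) (kL = 0.169 s⁻¹)
    starting complex + incoming ligand → leaving ligand + complex with one exchanged (k = 6.08 L mol⁻¹ s⁻¹)
    complex with one exchanged + incoming ligand → leaving ligand + complex with two exchanged (k = 4.34 L mol⁻¹ s⁻¹)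

In south-east the first exchange had half its turnover behind it by 0.787 min and the crossing by 1.31 min, with [incoming ligand] at 0.00442 M after 2.00 min. By 4.00 min it stood at 0.00895 M, with 0.0700 % of starting complex and 1.71 % of complex with one exchanged left.

For a neighbour flask, south-east with 0.15 M of starting complex, S gives T = 2.73 min, a line at 80.9 % and a tail at 93.9 %, so the line is the estimate. The computed neighbour flask holds 82.4 % of complex with two exchanged.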